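**Retrosynthetic overview**

1. Side chain last: the 1,3-diketone is cut between the CH3 of a ring methyl ketone (11) and an O-benzyl feruloyl chloride (soft-enolisation C-acylation); both benzyl ethers then fall in one step.
2. Ring: the cyclohexene holds a Claisen retron, O=C–C1–C2(H)(3,4-dimethoxyphenyl)–C3=C4. An Ireland–Claisen ring transposition of the silyl ketene acetal of trans-δ-lactone 6 forms C1–C2, creates C3=C4 and cleaves the lactone C4–O bond, a temporary tether that is not in the target.
3. Stereocenters: one carbinol center is set by catalysis (Keck allylation). It directs the aryl-bearing center C6 (Rh 1,4-addition, trans) and is then traded for C2 in the boat [3,3] shift. C1 emerges cis and is equilibrated to the all-trans array at the ketone stage.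
4. Ring order: sacrificial dihydropyranone by RCM, then trans-lactone, then the carbocycle by Claisen (the lactone ring is consumed).

Key step: step 5

Remark: ring atoms carry the locants of the target's IUPAC name (C1 acyl, C2 3,4-dimethoxyphenyl, C3=C4, C5 H2, C6 4-hydroxy-3-methoxyphenyl). The 1,3-diketone is written as the chelated enol of the target SMILES; keto and enol forms are treated as one compound. Compounds 1, 5 and 12 are assumed to be purchased.

**Route**

Step 1
Reactants: 1 (E)-3-(3,4-dimethoxyphenyl)prop-2-enal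
Product: 2 (1E,3R)-1-(3,4-dimethoxyphenyl)hexa-1,5-dien-3-ol
Conditions: allylSnBu3, (R)-BINOL (10 mol %), Ti(Oi-Pr)4 (10 mol %), 4 Å MS, CH2Cl2, −20 °C
Reagents that add atoms: allyltributylstannane, C=CC[Sn](CCCC)(CCCC)CCCC
Why: Keck asymmetric allylation, in which the (R)-BINOL–Ti(IV) Lewis acid activates the enal for 1,2-addition and directs allyl transfer to the Re face, should set the (R)-carbinol that later serves as the sacrificial C–O stereocenter, leaving the E-alkene untouched.

Step 2
Reactants: 2 (1E,3R)-1-(3,4-dimethoxyphenyl)hexa-1,5-dien-3-ol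
Product: 3 (1E,3R)-1-(3,4-dimethoxyphenyl)hexa-1,5-dien-3-yl prop-2-enoate
Conditions: acryloyl chloride, Et3N, CH2Cl2, 0 °C
Reagents that add atoms: acryloyl chloride, C=CC(=O)Cl
Why: O-acylation of a secondary allylic alcohol with an acid chloride under amine base (esterification) leaves the stereocenter and both alkenes unchanged.

Step 3
Reactants: 3 (1E,3R)-1-(3,4-dimethoxyphenyl)hexa-1,5-dien-3-yl prop-2-enoate
Product: 4 (6R)-6-[(E)-2-(3,4-dimethoxyphenyl)ethenyl]-5,6-dihydro-2H-pyran-2-one
Conditions: Grubbs I (5 mol %), CH2Cl2 (0.01 M), 40 °C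
Reagents that add atoms: none
Why: Ring-closing metathesis, in which the catalyst loads on the terminal allyl alkene and closes onto the acrylate with loss of ethylene, should give the six-membered enoate because the 1,2-disubstituted styryl alkene reacts more slowly, as is established for 6-styryl-5,6-dihydropyran-2-ones; no stereocenter is affected.

Step 4
Reactants: 4 (6R)-6-[(E)-2-(3,4-dimethoxyphenyl)ethenyl]-5,6-dihydro-2H-pyran-2-one; 5 [4-(benzyloxy)-3-methoxyphenyl]boronic acid
Product: 6 (4S,6R)-4-[4-(benzyloxy)-3-methoxyphenyl]-6-[(E)-2-(3,4-dimethoxyphenyl)ethenyl]oxan-2-one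
Conditions: 5 (2 equiv), [Rh(cod)OH]2 (2.5 mol %), dioxane/H2O 10:1, 40 °C
Reagents that add atoms: [4-(benzyloxy)-3-methoxyphenyl]boronic acid (5), COc1cc(B(O)O)ccc1OCc1ccccc1
Why: Hayashi–Miyaura rhodium-catalysed 1,4-addition, in which aryl–Rh(I) inserts the enoate on the face anti to the pseudo-equatorial C6 styryl group (axial attack on the half-chair), should set C4 as S (trans to the styryl group) by substrate control, and the neutral medium should spare the allylic lactone C–O bond and the benzyl ether.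

Step 5
Reactants: 6 (4S,6R)-4-[4-(benzyloxy)-3-methoxyphenyl]-6-[(E)-2-(3,4-dimethoxyphenyl)ethenyl]oxan-2-one
Product: 9 (1S,2R,6S)-6-[4-(benzyloxy)-3-methoxyphenyl]-2-(3,4-dimethoxyphenyl)cyclohex-3-ene-1-carboxylic acid, via silyl ketene acetal 7 (not isolated), via TBS ester 8 (not isolated)
Conditions: LDA, TBSCl, DMPU, THF, −78 → 23 °C; PhMe, 105 °C; then 1 M HCl, THF, 23 °C
Reagents that add atoms: none
Why: Deprotonation and O-silylation turn the lactone into its cyclic silyl ketene acetal 7, an allyl vinyl ether whose vinyl part (C=C–OSi) and allyl part (O–CH–CH=CH–aryl) are tied by the two-carbon bridge C5–C6, so the [3,3] shift (Ireland–Claisen rearrangement of a lactone enolate, the known carbocycle-forming lactone Claisen) can only pass through a boat transition state of bicyclo[2.2.2]-like shape. The cyclohexene is closed by suprafacial C1–C2 bond formation on the face of the ketene acetal that carries the pseudo-axial styryl arm while the temporary C4–O bond breaks and C3=C4 appears, i.e. a ring transposition of the six-membered lactone into the six-membered carbocycle, not a cyclisation of an open chain. C2 is set by chirality transfer from the carbinol center (which becomes sp2 C4) through the E-alkene geometry, the aryl group sitting in the outside position of the boat and therefore ending cis to the carboxyl group. C1 is set by the ring constraint (new bond syn to the styryl arm), and because the C6 aryl group of the trans-lactone lies on the opposite face of the lactone it also ends cis to the carboxyl group, so the all-cis acid 9 is expected. The selectivity needed is complete fidelity of the transfer, i.e. no heterolysis of the doubly activated allylic C–O bond, which the basic non-ionising medium and the intramolecular concerted path should secure; the trans-lactone is the matched diastereomer because its aryl group points away from the incoming styryl terminus. The cis configuration at the enolisable C1 is corrected in step 6.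

Step 6
Reactants: 9 (1S,2R,6S)-6-[4-(benzyloxy)-3-methoxyphenyl]-2-(3,4-dimethoxyphenyl)cyclohex-3-ene-1-carboxylic acid
Product: 11 1-[(1R,2R,6S)-6-[4-(benzyloxy)-3-methoxyphenyl]-2-(3,4-dimethoxyphenyl)cyclohex-3-en-1-yl]ethan-1-one, via all-cis methyl ketone 10 (not isolated)
Conditions: MeLi (3.5 equiv), THF, 0 → 23 °C; inverse quench into MeOH, then 60 °C; aq. NH4Cl
Reagents that add atoms: methyllithium, [Li]C
Why: Addition of methyllithium to the lithium carboxylate gives a dilithio gem-diolate that releases the methyl ketone only on the inverse methanol quench (so no tertiary alcohol should form), and the lithium methoxide generated there should equilibrate the enolisable C1 from the axial all-cis arrangement to the thermodynamically preferred all-equatorial (1R) ketone, while C2 and C6, which carry no acidifying group, stay fixed.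

Step 7
Reactants: 11 1-[(1R,2R,6S)-6-[4-(benzyloxy)-3-methoxyphenyl]-2-(3,4-dimethoxyphenyl)cyclohex-3-en-1-yl]ethan-1-one; 12 (E)-3-[4-(benzyloxy)-3-methoxyphenyl]prop-2-enoic acid
Product: 14 (2Z,4E)-5-[4-(benzyloxy)-3-methoxyphenyl]-1-[(1R,2R,6S)-6-[4-(benzyloxy)-3-methoxyphenyl]-2-(3,4-dimethoxyphenyl)cyclohex-3-en-1-yl]-3-hydroxypenta-2,4-dien-1-one, via acid chloride 13 (not isolated)
Conditions: 12, (COCl)2, DMF (cat.), CH2Cl2, 0 → 23 °C, evaporate; then 11, MgBr2·OEt2, i-Pr2NEt, CH2Cl2, 23 °C; 1 M HCl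
Reagents that add atoms: (E)-3-[4-(benzyloxy)-3-methoxyphenyl]prop-2-enoic acid (12), COc1cc(/C=C/C(=O)O)ccc1OCc1ccccc1
Why: Soft-enolisation C-acylation of a methyl ketone with an acid chloride should enolise the unhindered methyl group and not the shielded C1 methine, the magnesium diketonate formed protects the product from a second acylation, and C1 already has its thermodynamic configuration, so reversible enolisation cannot erode it.

Step 8
Reactants: 14 (2Z,4E)-5-[4-(benzyloxy)-3-methoxyphenyl]-1-[(1R,2R,6S)-6-[4-(benzyloxy)-3-methoxyphenyl]-2-(3,4-dimethoxyphenyl)cyclohex-3-en-1-yl]-3-hydroxypenta-2,4-dien-1-one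
Product: 15 (2Z,4E)-1-[(1R,2R,6S)-2-(3,4-dimethoxyphenyl)-6-(4-hydroxy-3-methoxyphenyl)cyclohex-3-en-1-yl]-3-hydroxy-5-(4-hydroxy-3-methoxyphenyl)penta-2,4-dien-1-one
Conditions: BCl3, C6HMe5, CH2Cl2, −78 °C; then MeOH, aq. HCl
Reagents that add atoms: none
Why: Lewis-acid debenzylation of aryl benzyl ethers with BCl3 and the cation scavenger pentamethylbenzene at −78 °C should cleave both O–benzyl bonds (helped by chelation to the neighbouring methoxy groups) without reducing the alkenes or cleaving the aryl methyl ethers, the transient boron diketonate being hydrolysed on work-up; no stereocenter is involved.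

**Compound list**

1 | (E)-3-(3,4-dimethoxyphenyl)prop-2-enal | COc1ccc(/C=C/C=O)cc1OC | starting material
2 | (1E,3R)-1-(3,4-dimethoxyphenyl)hexa-1,5-dien-3-ol | C=CC[C@@H](O)/C=C/c1ccc(OC)c(OC)c1 | intermediate
3 | (1E,3R)-1-(3,4-dimethoxyphenyl)hexa-1,5-dien-3-yl prop-2-enoate | C=CC[C@@H](OC(=O)C=C)/C=C/c1ccc(OC)c(OC)c1 | intermediate
4 | (6R)-6-[(E)-2-(3,4-dimethoxyphenyl)ethenyl]-5,6-dihydro-2H-pyran-2-one | O=C1C=CC[C@H](/C=C/c2ccc(OC)c(OC)c2)O1 | intermediate
5 | [4-(benzyloxy)-3-methoxyphenyl]boronic acid | COc1cc(B(O)O)ccc1OCc1ccccc1 | starting material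
6 | (4S,6R)-4-[4-(benzyloxy)-3-methoxyphenyl]-6-[(E)-2-(3,4-dimethoxyphenyl)ethenyl]oxan-2-one (trans-lactone) | O=C1C[C@@H](c2ccc(OCc3ccccc3)c(OC)c2)C[C@H](/C=C/c2ccc(OC)c(OC)c2)O1 | intermediate
7 | tert-butyl{[(2R,4S)-4-[4-(benzyloxy)-3-methoxyphenyl]-2-[(E)-2-(3,4-dimethoxyphenyl)ethenyl]-3,4-dihydro-2H-pyran-6-yl]oxy}dimethylsilane (silyl ketene acetal) | CC(C)(C)[Si](C)(C)OC1=C[C@@H](c2ccc(OCc3ccccc3)c(OC)c2)C[C@H](/C=C/c2ccc(OC)c(OC)c2)O1 | intermediate
8 | tert-butyldimethylsilyl (1S,2R,6S)-6-[4-(benzyloxy)-3-methoxyphenyl]-2-(3,4-dimethoxyphenyl)cyclohex-3-ene-1-carboxylate | CC(C)(C)[Si](C)(C)OC(=O)[C@H]1[C@@H](c2ccc(OCc3ccccc3)c(OC)c2)CC=C[C@H]1c1ccc(OC)c(OC)c1 | intermediate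
9 | (1S,2R,6S)-6-[4-(benzyloxy)-3-methoxyphenyl]-2-(3,4-dimethoxyphenyl)cyclohex-3-ene-1-carboxylic acid (all-cis) | OC(=O)[C@H]1[C@@H](c2ccc(OCc3ccccc3)c(OC)c2)CC=C[C@H]1c1ccc(OC)c(OC)c1 | intermediate
10 | 1-[(1S,2R,6S)-6-[4-(benzyloxy)-3-methoxyphenyl]-2-(3,4-dimethoxyphenyl)cyclohex-3-en-1-yl]ethan-1-one (all-cis) | CC(=O)[C@H]1[C@@H](c2ccc(OCc3ccccc3)c(OC)c2)CC=C[C@H]1c1ccc(OC)c(OC)c1 | intermediate
11 | 1-[(1R,2R,6S)-6-[4-(benzyloxy)-3-methoxyphenyl]-2-(3,4-dimethoxyphenyl)cyclohex-3-en-1-yl]ethan-1-one (all-trans) | CC(=O)[C@@H]1[C@@H](c2ccc(OCc3ccccc3)c(OC)c2)CC=C[C@H]1c1ccc(OC)c(OC)c1 | intermediate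
12 | (E)-3-[4-(benzyloxy)-3-methoxyphenyl]prop-2-enoic acid | COc1cc(/C=C/C(=O)O)ccc1OCc1ccccc1 | starting material
13 | (E)-3-[4-(benzyloxy)-3-methoxyphenyl]prop-2-enoyl chloride | COc1cc(/C=C/C(=O)Cl)ccc1OCc1ccccc1 | intermediate
14 | (2Z,4E)-5-[4-(benzyloxy)-3-methoxyphenyl]-1-[(1R,2R,6S)-6-[4-(benzyloxy)-3-methoxyphenyl]-2-(3,4-dimethoxyphenyl)cyclohex-3-en-1-yl]-3-hydroxypenta-2,4-dien-1-one | COc1cc(/C=C/C(O)=C/C(=O)[C@@H]2[C@@H](c3ccc(OCc4ccccc4)c(OC)c3)CC=C[C@H]2c2ccc(OC)c(OC)c2)ccc1OCc1ccccc1 | intermediate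
15 | (2Z,4E)-1-[(1R,2R,6S)-2-(3,4-dimethoxyphenyl)-6-(4-hydroxy-3-methoxyphenyl)cyclohex-3-en-1-yl]-3-hydroxy-5-(4-hydroxy-3-methoxyphenyl)penta-2,4-dien-1-one | COc1cc(/C=C/C(O)=C/C(=O)[C@@H]2[C@@H](c3ccc(O)c(OC)c3)CC=C[C@H]2c2ccc(OC)c(OC)c2)ccc1O | target

**Step count and risks**

Total step count: 8. Longest linear sequence: 8 (1 → 15).

Steps most likely to fail:

Step 5. The allylic C–O bond of ketene acetal 7 is doubly activated (cinnamyl-type, electron-rich arene) and may ionise before the concerted shift, which would scramble the transferred chirality or end in elimination; self-condensation or C-silylation of the lactone enolate may also compete. The fallback gives up the tether and joins diene and dienophile directly; it sets out from 1 and 12 and comes back at 11. Wittig methylenation of 1 (Ph3P=CH2, THF) should give (E)-1-(3,4-dimethoxyphenyl)buta-1,3-diene F1, and 12 with methyllithium should give (E)-4-[4-(benzyloxy)-3-methoxyphenyl]but-3-en-2-one F2. A thermal Diels–Alder reaction of F1 with F2 (PhMe, 150 °C, BHT, sealed tube, or high pressure) should give the ortho adducts. The exo adduct is separated from the endo diastereomer rac-1-[(1R,2S,6S)-6-[4-(benzyloxy)-3-methoxyphenyl]-2-(3,4-dimethoxyphenyl)cyclohex-3-en-1-yl]ethan-1-one F4 and is obtained as the racemate of 11 and its mirror image 1-[(1S,2S,6R)-6-[4-(benzyloxy)-3-methoxyphenyl]-2-(3,4-dimethoxyphenyl)cyclohex-3-en-1-yl]ethan-1-one F3. Preparative chromatography on a chiral stationary phase then returns 11.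

Step 6. Addition to the hindered axial carboxylate may be slow and lose out to proton abstraction, over-addition may occur during the quench, or the equilibration at C1 may stay incomplete. The fallback reverses the roles of the two partners, so that the ring becomes the acyl donor; it sets out from 9 and comes back at 14. Esterification (TMSCHN2, MeOH/PhMe) should give methyl (1S,2R,6S)-6-[4-(benzyloxy)-3-methoxyphenyl]-2-(3,4-dimethoxyphenyl)cyclohex-3-ene-1-carboxylate F5. NaOMe in MeOH at reflux should equilibrate it to the all-trans methyl (1R,2R,6S)-ester F6, and aqueous NaOH added to the same pot should saponify it to the all-trans (1R,2R,6S)-carboxylic acid F7. Oxalyl chloride converts F7 into the (1R,2R,6S)-carbonyl chloride F8, which C-acylates the magnesium enolate of the enone F2 of the first fallback (MgBr2·OEt2, i-Pr2NEt, CH2Cl2) to give 14.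

Step 8. Chelation-assisted loss of methyl ethers, Friedel–Crafts benzylation of the electron-rich rings or acid-induced decomposition of the dienone–enol may accompany the double debenzylation of the finished curcuminoid. The fallback moves the deprotection to the robust ketone and forms the side-chain alkene by aldol condensation instead of acylation; it sets out from 11 and comes back at 15. BCl3/C6HMe5 at −78 °C on 11 should give 1-[(1R,2R,6S)-2-(3,4-dimethoxyphenyl)-6-(4-hydroxy-3-methoxyphenyl)cyclohex-3-en-1-yl]ethan-1-one F9. Claisen condensation with ethyl acetate (NaH, THF, one extra equivalent of base for the phenoxide) should give 1-[(1R,2R,6S)-2-(3,4-dimethoxyphenyl)-6-(4-hydroxy-3-methoxyphenyl)cyclohex-3-en-1-yl]butane-1,3-dione F10. A boron-templated aldol condensation with unprotected vanillin (B2O3, B(On-Bu)3, n-BuNH2, EtOAc, 80 °C; then dilute HCl) should react only at the methyl terminus and give 15 without a final deprotection.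

**Further compounds**

F1 | step 5 | (E)-1-(3,4-dimethoxyphenyl)buta-1,3-diene | C=C/C=C/c1ccc(OC)c(OC)c1
F2 | step 5 | (E)-4-[4-(benzyloxy)-3-methoxyphenyl]but-3-en-2-one | CC(=O)/C=C/c1ccc(OCc2ccccc2)c(OC)c1
F3 | step 5 | 1-[(1S,2S,6R)-6-[4-(benzyloxy)-3-methoxyphenyl]-2-(3,4-dimethoxyphenyl)cyclohex-3-en-1-yl]ethan-1-one (mirror image of 11) | CC(=O)[C@H]1[C@H](c2ccc(OCc3ccccc3)c(OC)c2)CC=C[C@@H]1c1ccc(OC)c(OC)c1
F4 | step 5 | rac-1-[(1R,2S,6S)-6-[4-(benzyloxy)-3-methoxyphenyl]-2-(3,4-dimethoxyphenyl)cyclohex-3-en-1-yl]ethan-1-one (endo adduct, one enantiomer drawn) | CC(=O)[C@@H]1[C@@H](c2ccc(OCc3ccccc3)c(OC)c2)CC=C[C@@H]1c1ccc(OC)c(OC)c1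
F5 | step 6 | methyl (1S,2R,6S)-6-[4-(benzyloxy)-3-methoxyphenyl]-2-(3,4-dimethoxyphenyl)cyclohex-3-ene-1-carboxylate | COC(=O)[C@H]1[C@@H](c2ccc(OCc3ccccc3)c(OC)c2)CC=C[C@H]1c1ccc(OC)c(OC)c1
F6 | step 6 | methyl (1R,2R,6S)-6-[4-(benzyloxy)-3-methoxyphenyl]-2-(3,4-dimethoxyphenyl)cyclohex-3-ene-1-carboxylate | COC(=O)[C@@H]1[C@@H](c2ccc(OCc3ccccc3)c(OC)c2)CC=C[C@H]1c1ccc(OC)c(OC)c1
F7 | step 6 | (1R,2R,6S)-6-[4-(benzyloxy)-3-methoxyphenyl]-2-(3,4-dimethoxyphenyl)cyclohex-3-ene-1-carboxylic acid | OC(=O)[C@@H]1[C@@H](c2ccc(OCc3ccccc3)c(OC)c2)CC=C[C@H]1c1ccc(OC)c(OC)c1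
F8 | step 6 | (1R,2R,6S)-6-[4-(benzyloxy)-3-methoxyphenyl]-2-(3,4-dimethoxyphenyl)cyclohex-3-ene-1-carbonyl chloride | ClC(=O)[C@@H]1[C@@H](c2ccc(OCc3ccccc3)c(OC)c2)CC=C[C@H]1c1ccc(OC)c(OC)c1
F9 | step 8 | 1-[(1R,2R,6S)-2-(3,4-dimethoxyphenyl)-6-(4-hydroxy-3-methoxyphenyl)cyclohex-3-en-1-yl]ethan-1-one | CC(=O)[C@@H]1[C@@H](c2ccc(O)c(OC)c2)CC=C[C@H]1c1ccc(OC)c(OC)c1
F10 | step 8 | 1-[(1R,2R,6S)-2-(3,4-dimethoxyphenyl)-6-(4-hydroxy-3-methoxyphenyl)cyclohex-3-en-1-yl]butane-1,3-dione | CC(=O)CC(=O)[C@@H]1[C@@H](c2ccc(O)c(OC)c2)CC=C[C@H]1c1ccc(OC)c(OC)c1
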